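The route rests on cutting the hexadecanoyl chain between C3 and C4. Because C3 is β to the ester carbonyl C1, this bond is the one made when an alkyl radical adds to an acrylate: C1–C3 is carried by the acrylate ester at the benzylic CH2–O of the methoxy-bearing ring of the intact, unprotected diaryl ether, and C4–C16 is a tridecyl radical released from tetradecanoic acid (as its N-acyloxyphthalimide) by photoreductive loss of CO2. One decarboxylative Giese addition thus joins tail and aromatic core and ends the synthesis. The core comes from an Ullmann coupling of an ortho-formylated catechol monobenzyl ether with a benzylated bromocresol.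

Key step: step 10

Remark: the target has no stereocentre and no stereogenic double bond; the SMILES describes one achiral compound, so no step has to control configuration.

Step 1
Reactants: 1 2-hydroxy-4-methoxybenzaldehyde
Product: 2 2-(benzyloxy)-4-methoxybenzaldehyde
Conditions: BnBr, K2CO3, DMF, 60 °C
Reagents that add atoms: benzyl bromide, BrCc1ccccc1
Why: Williamson etherification of the acidic ortho-formyl phenol should mask the oxygen that later becomes the free OH next to the diaryl ether oxygen.

Step 2
Reactants: 2 2-(benzyloxy)-4-methoxybenzaldehyde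
Product: 4 2-(benzyloxy)-4-methoxyphenol, via aryl formate 3 (not isolated)
Conditions: mCPBA, CH2Cl2, 0 °C to rt; then K2CO3, MeOH, rt
Reagents that add atoms: mCPBA (3-chloroperoxybenzoic acid), OOC(=O)c1cccc(Cl)c1
Why: Baeyer–Villiger oxidation of an ortho,para-dialkoxybenzaldehyde proceeds by migration of the electron-rich aryl group to the aryl formate, which mild methanolysis should cleave to the phenol.

Step 3
Reactants: 4 2-(benzyloxy)-4-methoxyphenol
Product: 5 3-(benzyloxy)-2-hydroxy-5-methoxybenzaldehyde
Conditions: MgCl2, Et3N, (CH2O)n, MeCN, reflux
Reagents that add atoms: paraformaldehyde (reacts as formaldehyde), C=O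
Why: Magnesium-phenoxide-directed ortho-formylation (Casnati–Skattebøl reaction) should place the formyl group at the only free ortho carbon, the other ortho carbon bearing OBn and the para carbon OMe.

Step 4
Reactants: 6 3-bromo-5-methylphenol
Product: 7 1-(benzyloxy)-3-bromo-5-methylbenzene
Conditions: BnBr, K2CO3, acetone, reflux
Reagents that add atoms: benzyl bromide, BrCc1ccccc1
Why: Williamson etherification should protect the phenol so that the bromoarene cannot couple with itself in the next step.

Step 5
Reactants: 5 3-(benzyloxy)-2-hydroxy-5-methoxybenzaldehyde; 7 1-(benzyloxy)-3-bromo-5-methylbenzene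
Product: 8 3-(benzyloxy)-2-[3-(benzyloxy)-5-methylphenoxy]-5-methoxybenzaldehyde
Conditions: CuI (10 mol%), picolinic acid (20 mol%), K3PO4, DMSO, 90 °C, Ar
Reagents that add atoms: none
Why: Ullmann-type Cu(I)-catalysed C–O coupling with a picolinate ligand is the variant suited to doubly ortho-substituted phenols, the aryl bromide is unhindered, and the benzyl ethers and the non-enolisable aldehyde should be inert.

Step 6
Reactants: 8 3-(benzyloxy)-2-[3-(benzyloxy)-5-methylphenoxy]-5-methoxybenzaldehyde
Product: 9 {3-(benzyloxy)-2-[3-(benzyloxy)-5-methylphenoxy]-5-methoxyphenyl}methanol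
Conditions: NaBH4, MeOH–THF, 0 °C
Reagents that add atoms: none
Why: Borohydride reduction of the aryl aldehyde should give the benzylic alcohol without touching the ethers.

Step 7
Reactants: 9 {3-(benzyloxy)-2-[3-(benzyloxy)-5-methylphenoxy]-5-methoxyphenyl}methanol
Product: 10 3-(hydroxymethyl)-2-(3-hydroxy-5-methylphenoxy)-5-methoxyphenol (core triol)
Conditions: H2 (1 atm), 10% Pd/C, EtOAc, rt, stopped after uptake of 2 equiv
Reagents that add atoms: none
Why: Catalytic hydrogenolysis cleaves both aryl benzyl ethers, while the benzylic alcohol, unactivated in neutral ethyl acetate, and the diaryl ether should be retained.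

Step 8
Reactants: 10 3-(hydroxymethyl)-2-(3-hydroxy-5-methylphenoxy)-5-methoxyphenol; 11 acrylic acid
Product: 12 [3-hydroxy-2-(3-hydroxy-5-methylphenoxy)-5-methoxyphenyl]methyl acrylate
Conditions: PPh3, DIAD, THF, 0 °C (betaine pre-formed, then 10 and 11 added), to rt
Reagents that add atoms: none
Why: Mitsunobu esterification activates only the aliphatic benzylic hydroxyl as its alkoxyphosphonium ion, which is displaced by the carboxylate, a far more acidic pronucleophile than the two phenols, so these should stay free.

Step 9
Reactants: 13 tetradecanoic acid
Product: 14 1,3-dioxoisoindolin-2-yl tetradecanoate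
Conditions: N-hydroxyphthalimide, DIC, DMAP (cat.), CH2Cl2, rt
Reagents that add atoms: N-hydroxyphthalimide, ON1C(=O)c2ccccc2C1=O
Why: Carbodiimide-mediated (Steglich-type) esterification should convert the fatty acid into its redox-active N-acyloxyphthalimide.

Step 10
Reactants: 12 [3-hydroxy-2-(3-hydroxy-5-methylphenoxy)-5-methoxyphenyl]methyl acrylate; 14 1,3-dioxoisoindolin-2-yl tetradecanoate
Product: 15 betaethrin H
Conditions: 14 (2 equiv), Hantzsch ester (diethyl 1,4-dihydro-2,6-dimethylpyridine-3,5-dicarboxylate, 2 equiv), Ru(bpy)3(PF6)2 (2 mol%), CH2Cl2–THF, blue LEDs (450 nm), rt, degassed, no amine base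
Reagents that add atoms: none
Why: Photoexcited Ru(II) is reductively quenched by the Hantzsch ester, and the resulting Ru(I) transfers an electron to 14, whose radical anion fragments to phthalimide anion, CO2 and the primary tridecyl radical. This nucleophilic radical adds to the unsubstituted terminal CH2 of the acrylate in 12 (the future C3), which creates the C3–C4 bond, and the electrophilic α-ester radical is then quenched by hydrogen transfer from the Hantzsch ester. The closest known reaction type is the reductive decarboxylative Giese addition of N-acyloxyphthalimides to acrylates. No ring is closed and no stereocentre is formed. The step needs chemoselectivity for C=C addition over phenol O–H abstraction, phenol acylation by the active ester, oxa-Michael addition and telomerisation; the purely reductive, base-free manifold should leave the electron-rich diaryl ether and the neutral phenols untouched, alkyl radical addition to an acrylate should outpace abstraction from these ArO–H bonds, and excess Hantzsch ester with the acrylate as limiting reagent should stop the chain after one addition.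

Compound list
1 | 2-hydroxy-4-methoxybenzaldehyde | O=Cc1ccc(OC)cc1O | starting material
2 | 2-(benzyloxy)-4-methoxybenzaldehyde | O=Cc1ccc(OC)cc1OCc1ccccc1 | intermediate
3 | aryl formate: 2-(benzyloxy)-4-methoxyphenyl formate (not isolated) | O=COc1ccc(OC)cc1OCc1ccccc1 | intermediate
4 | 2-(benzyloxy)-4-methoxyphenol | Oc1ccc(OC)cc1OCc1ccccc1 | intermediate
5 | 3-(benzyloxy)-2-hydroxy-5-methoxybenzaldehyde | O=Cc1cc(OC)cc(OCc2ccccc2)c1O | intermediate
6 | 3-bromo-5-methylphenol | Cc1cc(O)cc(Br)c1 | starting material
7 | 1-(benzyloxy)-3-bromo-5-methylbenzene | Cc1cc(Br)cc(OCc2ccccc2)c1 | intermediate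
8 | 3-(benzyloxy)-2-[3-(benzyloxy)-5-methylphenoxy]-5-methoxybenzaldehyde | O=Cc1cc(OC)cc(OCc2ccccc2)c1Oc1cc(C)cc(OCc2ccccc2)c1 | intermediate
9 | {3-(benzyloxy)-2-[3-(benzyloxy)-5-methylphenoxy]-5-methoxyphenyl}methanol | OCc1cc(OC)cc(OCc2ccccc2)c1Oc1cc(C)cc(OCc2ccccc2)c1 | intermediate
10 | 3-(hydroxymethyl)-2-(3-hydroxy-5-methylphenoxy)-5-methoxyphenol (core triol) | OCc1cc(OC)cc(O)c1Oc1cc(C)cc(O)c1 | intermediate
11 | acrylic acid | C=CC(=O)O | starting material
12 | [3-hydroxy-2-(3-hydroxy-5-methylphenoxy)-5-methoxyphenyl]methyl acrylate | C=CC(=O)OCc1cc(OC)cc(O)c1Oc1cc(C)cc(O)c1 | intermediate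
13 | tetradecanoic acid | CCCCCCCCCCCCCC(=O)O | starting material
14 | 1,3-dioxoisoindolin-2-yl tetradecanoate | CCCCCCCCCCCCCC(=O)ON1C(=O)c2ccccc2C1=O | intermediate
15 | betaethrin H: [3-hydroxy-2-(3-hydroxy-5-methylphenoxy)-5-methoxyphenyl]methyl hexadecanoate | CCCCCCCCCCCCCCCC(=O)OCc1cc(OC)cc(O)c1Oc1cc(C)cc(O)c1 | target

Total step count: 10.
Longest linear sequence: 8 steps (steps 1, 2, 3, 5, 6, 7, 8 and 10).

Steps most likely to fail

Step 10 (key step). The radical addition may be eroded by telomerisation of the acrylate, by premature reduction of the tridecyl radical, or by interference of the free phenols through hydrogen transfer or acyl transfer from the active ester. The fallback makes the same C3–C4 bond by olefin cross-metathesis and diimide reduction. It sets out from triol 10: Mitsunobu esterification with but-3-enoic acid (PPh3, DIAD, THF, 0 °C) should give [3-hydroxy-2-(3-hydroxy-5-methylphenoxy)-5-methoxyphenyl]methyl but-3-enoate F1. Cross-metathesis of F1 with excess tetradec-1-ene (second-generation Ru benzylidene catalyst, CH2Cl2, 40 °C) should give [3-hydroxy-2-(3-hydroxy-5-methylphenoxy)-5-methoxyphenyl]methyl (E)-hexadec-3-enoate F2, for which an E/Z mixture is acceptable. Diimide reduction (2-nitrobenzenesulfonyl hydrazide, Et3N, CH2Cl2, rt) would then saturate the C3=C4 bond without hydrogenolysis of the benzylic ester, and the fallback comes back to the route at target 15.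

Step 5. The copper-catalysed coupling may stall because the doubly ortho-substituted, chelating and electron-poor phenoxide of 5 is a weak nucleophile, leaving protodebromination of 7 to compete. The fallback reverses the polarity of the coupling. It sets out from phenol 5: Tf2O and pyridine (CH2Cl2, 0 °C) should give 2-(benzyloxy)-6-formyl-4-methoxyphenyl trifluoromethanesulfonate F3, an aryl electrophile activated by its ortho formyl group. Pd-catalysed C–O coupling (Pd(OAc)2, t-BuXPhos, K3PO4, toluene, 100 °C) with the unhindered 3-(benzyloxy)-5-methylphenol F4, obtained from orcinol by statistical monobenzylation (BnBr, K2CO3, acetone), would give the diaryl ether, and the fallback comes back to the route at 8.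

Step 8. The Mitsunobu esterification may lose chemoselectivity through O-alkylation of a phenol by the activated benzylic alcohol, or lose reagent through conjugate addition of the phosphine to acrylic acid. The fallback is an enzymatic acylation. It sets out from triol 10: immobilised Candida antarctica lipase B with vinyl acrylate in MTBE at 40 °C is expected to transesterify only the primary aliphatic hydroxyl, and it comes back to the route directly at acrylate 12 without any new intermediate.

Further compounds
F1 | step 10 | [3-hydroxy-2-(3-hydroxy-5-methylphenoxy)-5-methoxyphenyl]methyl but-3-enoate | C=CCC(=O)OCc1cc(OC)cc(O)c1Oc1cc(C)cc(O)c1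
F2 | step 10 | [3-hydroxy-2-(3-hydroxy-5-methylphenoxy)-5-methoxyphenyl]methyl (E)-hexadec-3-enoate | CCCCCCCCCCCC/C=C/CC(=O)OCc1cc(OC)cc(O)c1Oc1cc(C)cc(O)c1
F3 | step 5 | 2-(benzyloxy)-6-formyl-4-methoxyphenyl trifluoromethanesulfonate | O=Cc1cc(OC)cc(OCc2ccccc2)c1OS(=O)(=O)C(F)(F)F
F4 | step 5 | 3-(benzyloxy)-5-methylphenol | Cc1cc(O)cc(OCc2ccccc2)c1
F0 | step 8 | none | none
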